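**Plan**

- Retrosynthesis: the three benzyl ethers are removed last. Ring B (the central naphthol) is then cut at C1–C8a and C4–C4a.
- Enabling feature: B-C1 to B-C4 carry O, naphthyl unit A, H and naphthyl unit C in sequence, which is the substitution of C3 to C6 of a 3-alkoxy-4,6-diaryl-2-pyrone. The remaining C4a–C8a edge with the C8 methoxy group corresponds to 3-methoxybenzyne.
- The pyrone is cut at C3–C4 and at the lactone C–O bond, giving a diaryl ynone and a benzyloxyacetate. The ynone is cut between carbonyl and alkyne, so one protected 2-naphthaldehyde supplies both outer units.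
- Forward order: naphthalene-1,8-diol gives the protected aldehyde, then the alkyne, then the ynone. The pyrone ring is built next, the carbocycle of ring B is closed by aryne cycloaddition with CO2 loss, and hydrogenolysis finishes the synthesis.
- Stereochemistry: the target has no stereocentre. The carbinol centre and the two bridgehead centres that appear on the way are racemic and are erased.

Key step: step 8

Remark: the target SMILES defines no axial configuration; the two biaryl axes are treated as not configurationally fixed, so no stereocontrol is planned.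

**Route**

Step 1
Reactants: 1 naphthalene-1,8-diol
Product: 2 8-methoxynaphthalen-1-ol
Conditions: MeI (1.05 equiv), K2CO3, acetone, reflux
Reagents that add atoms: iodomethane, CI
Why: Williamson etherification that should stop at the monoether, because the remaining hydroxyl is locked in a strong peri hydrogen bond to the new methoxy oxygen and is much less acidic.

Step 2
Reactants: 2 8-methoxynaphthalen-1-ol
Product: 4 1-hydroxy-8-methoxy-2-naphthaldehyde, via 2-(hydroxymethyl)-8-methoxynaphthalen-1-ol 3 (not isolated)
Conditions: MgCl2, Et3N, (CH2O)n, MeCN, reflux; aq HCl work-up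
Reagents that add atoms: formaldehyde (as paraformaldehyde), C=O
Why: Casnati–Skattebøl ortho-formylation, in which the magnesium naphthoxide delivers coordinated formaldehyde only to C2 and a second formaldehyde oxidises the hydroxymethyl intermediate 3 by hydride transfer.

Step 3
Reactants: 4 1-hydroxy-8-methoxy-2-naphthaldehyde
Product: 5 1-(benzyloxy)-8-methoxy-2-naphthaldehyde
Conditions: BnBr, K2CO3, DMF, 60 °C
Reagents that add atoms: benzyl bromide, BrCc1ccccc1
Why: Williamson benzylation of a salicylaldehyde-type phenol, where warm DMF with carbonate should overcome the chelated, flanked hydroxyl.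

Step 4
Reactants: 5 1-(benzyloxy)-8-methoxy-2-naphthaldehyde
Product: 6 1-(benzyloxy)-2-ethynyl-8-methoxynaphthalene
Conditions: dimethyl (1-diazo-2-oxopropyl)phosphonate, K2CO3, MeOH/THF, 0 °C to rt
Reagents that add atoms: dimethyl (1-diazo-2-oxopropyl)phosphonate, CC(=O)C(=[N+]=[N-])P(=O)(OC)OC
Why: Seyferth–Gilbert homologation in the Ohira–Bestmann form, which suits a non-enolisable aryl aldehyde and uses a carbonate base that leaves the ethers untouched.

Step 5
Reactants: 6 1-(benzyloxy)-2-ethynyl-8-methoxynaphthalene; 5 1-(benzyloxy)-8-methoxy-2-naphthaldehyde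
Product: 7 1,3-bis[1-(benzyloxy)-8-methoxynaphthalen-2-yl]prop-2-yn-1-ol (racemic)
Conditions: nBuLi, THF, −78 °C; then 5, −78 to 0 °C; H2O quench
Reagents that add atoms: none
Why: 1,2-addition of a lithium acetylide to an aromatic aldehyde, with the alkyne C–H removed selectively at −78 °C; the carbinol centre forms as a racemate and is erased in step 6.

Step 6
Reactants: 7 1,3-bis[1-(benzyloxy)-8-methoxynaphthalen-2-yl]prop-2-yn-1-ol
Product: 8 1,3-bis[1-(benzyloxy)-8-methoxynaphthalen-2-yl]prop-2-yn-1-one
Conditions: Dess–Martin periodinane, CH2Cl2, rt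
Reagents that add atoms: none
Why: Dess–Martin oxidation of a secondary alcohol that is both benzylic and propargylic, under neutral conditions that the ethers and the alkyne tolerate.

Step 7
Reactants: 8 1,3-bis[1-(benzyloxy)-8-methoxynaphthalen-2-yl]prop-2-yn-1-one; 9 methyl 2-(benzyloxy)acetate
Product: 11 3-(benzyloxy)-4,6-bis[1-(benzyloxy)-8-methoxynaphthalen-2-yl]-2H-pyran-2-one, via Michael adduct keto ester 10 (not isolated)
Conditions: 9, LiN(iPr)2, THF, −78 °C; then 8, −78 °C to rt; H2O quench; crude with cat. DBU, PhMe, 80 °C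
Reagents that add atoms: none
Why: Michael addition of an ester enolate to an ynone followed by lactonisation (ynone–ester pyrone annulation), in which the doubly activated CH(OBn) of adduct 10 is deprotonated to a dienolate that equilibrates the alkene geometry and closes through the ketone enolate oxygen onto the methyl ester with loss of methoxide.

Step 8
Reactants: 11 3-(benzyloxy)-4,6-bis[1-(benzyloxy)-8-methoxynaphthalen-2-yl]-2H-pyran-2-one; 12 3-methoxy-2-(trimethylsilyl)phenyl trifluoromethanesulfonate
Product: 15 1-(benzyloxy)-2,4-bis[1-(benzyloxy)-8-methoxynaphthalen-2-yl]-8-methoxynaphthalene, via 3-methoxybenzyne 13 (not isolated), via bridged lactone 14 (not isolated)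
Conditions: 12 (excess), CsF, MeCN/PhMe (1:1), rt to 60 °C
Reagents that add atoms: none
Why: Desilylation by fluoride with departure of triflate liberates aryne 13, whose strained triple bond engages C3 and C6 of the pyrone in a one-step, unevenly advanced [4+2] cycloaddition to give bicyclic lactone 14; cycloreversion with loss of CO2, driven by aromatisation, then gives the naphthalene. The closest known reaction type is the aryne/2-pyrone Diels–Alder–decarboxylation route to naphthalenes. The only ring closed is the substituted carbocycle of ring B (B-C1 to B-C4 with C4a and C8a), formed by intermolecular cycloaddition in which the B-C1–C8a and B-C4–C4a bonds arise together, the lactone bridge being transient. No stereocentre survives, since the two bridgehead centres of 14 form as a racemate and vanish with the CO2 bridge. The step needs one orientation of the unsymmetrical aryne: the 3-benzyloxy donor makes pyrone C6 the more nucleophilic diene terminus, so it should bond to the aryne carbon meta to OMe (the more electrophilic and less crowded one), which places C3–OBn on the carbon next to C–OMe and hence peri to the methoxy group in 15. The benzyl and methyl ethers carry no acidic hydrogen and should not intercept the aryne.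

Step 9
Reactants: 15 1-(benzyloxy)-2,4-bis[1-(benzyloxy)-8-methoxynaphthalen-2-yl]-8-methoxynaphthalene
Product: 16 2,4-bis(1-hydroxy-8-methoxynaphthalen-2-yl)-8-methoxynaphthalen-1-ol (CNP0482979.0)
Conditions: H2 (1 atm), Pd/C, THF/MeOH, rt
Reagents that add atoms: none
Why: Heterogeneous hydrogenolysis of three aryl benzyl ethers, under which methyl ethers and naphthalene rings should be inert at ambient pressure and temperature.

**Compound list**

1 | naphthalene-1,8-diol | Oc1cccc2cccc(O)c12 | starting material
2 | 8-methoxynaphthalen-1-ol | COc1cccc2cccc(O)c12 | intermediate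
3 | 2-(hydroxymethyl)-8-methoxynaphthalen-1-ol | COc1cccc2ccc(CO)c(O)c12 | intermediate (not isolated)
4 | 1-hydroxy-8-methoxy-2-naphthaldehyde | COc1cccc2ccc(C=O)c(O)c12 | intermediate
5 | 1-(benzyloxy)-8-methoxy-2-naphthaldehyde | COc1cccc2ccc(C=O)c(OCc3ccccc3)c12 | intermediate
6 | 1-(benzyloxy)-2-ethynyl-8-methoxynaphthalene | COc1cccc2ccc(C#C)c(OCc3ccccc3)c12 | intermediate
7 | 1,3-bis[1-(benzyloxy)-8-methoxynaphthalen-2-yl]prop-2-yn-1-ol (racemic) | COc1cccc2ccc(C(O)C#Cc3ccc4cccc(OC)c4c3OCc5ccccc5)c(OCc6ccccc6)c12 | intermediate
8 | 1,3-bis[1-(benzyloxy)-8-methoxynaphthalen-2-yl]prop-2-yn-1-one | COc1cccc2ccc(C(=O)C#Cc3ccc4cccc(OC)c4c3OCc5ccccc5)c(OCc6ccccc6)c12 | intermediate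
9 | methyl 2-(benzyloxy)acetate | COC(=O)COCc1ccccc1 | starting material
10 | methyl (Z)-2-(benzyloxy)-3,5-bis[1-(benzyloxy)-8-methoxynaphthalen-2-yl]-5-oxopent-3-enoate (racemic at C2; present as its lithium dienolate) | COC(=O)C(OCc1ccccc1)/C(c2ccc3cccc(OC)c3c2OCc4ccccc4)=C\C(=O)c5ccc6cccc(OC)c6c5OCc7ccccc7 | intermediate (not isolated)
11 | 3-(benzyloxy)-4,6-bis[1-(benzyloxy)-8-methoxynaphthalen-2-yl]-2H-pyran-2-one | O=c1oc(-c2ccc3cccc(OC)c3c2OCc4ccccc4)cc(-c5ccc6cccc(OC)c6c5OCc7ccccc7)c1OCc8ccccc8 | intermediate
12 | 3-methoxy-2-(trimethylsilyl)phenyl trifluoromethanesulfonate | COc1cccc(OS(=O)(=O)C(F)(F)F)c1[Si](C)(C)C | starting material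
13 | 3-methoxybenzyne (1-methoxy-2,3-didehydrobenzene) | COC1=CC=CC#C1 | intermediate (not isolated)
14 | racemic bridged lactone: 1,4-dihydronaphthalene bridged from C1 to C4 by C(=O)–O (carbonyl carbon on C1, oxygen on C4), with OBn at C1, the protected naphthyl groups at C2 and C4, H at C3 and OMe at C8 | O=C1OC2(c3ccc4cccc(OC)c4c3OCc5ccccc5)C=C(c6ccc7cccc(OC)c7c6OCc8ccccc8)C1(OCc9ccccc9)c%10c(OC)cccc%102 | intermediate (not isolated)
15 | 1-(benzyloxy)-2,4-bis[1-(benzyloxy)-8-methoxynaphthalen-2-yl]-8-methoxynaphthalene | COc1cccc2c(-c3ccc4cccc(OC)c4c3OCc5ccccc5)cc(-c6ccc7cccc(OC)c7c6OCc8ccccc8)c(OCc9ccccc9)c12 | intermediate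
16 | 2,4-bis(1-hydroxy-8-methoxynaphthalen-2-yl)-8-methoxynaphthalen-1-ol (CNP0482979.0) | COc1cccc2ccc(-c3cc(-c4ccc5cccc(OC)c5c4O)c4cccc(OC)c4c3O)c(O)c12 | target

**Count and risks**

Total steps: 9. Longest linear sequence: 9 steps (1 to 16); compounds 9 and 12 are purchased and enter directly, and aldehyde 5 is used in steps 4 and 5.

Steps most likely to fail:

1. Step 7. The hard lithium enolate may add 1,2 to the ynone carbonyl, or the benzyloxyacetate enolate may undergo [1,2]-Wittig rearrangement on warming, before conjugate addition occurs. The fallback sets out from 9 and 8 and rejoins the route at 10. Ester 9 would be converted with LiN(iPr)2 and Me3SiCl in THF at −78 °C into its silyl ketene acetal, (Z)-{[2-(benzyloxy)-1-methoxyethenyl]oxy}trimethylsilane F1. This soft nucleophile would be added to ynone 8 under TiCl4 in CH2Cl2 at −78 °C (Mukaiyama–Michael addition), and aqueous work-up should give keto ester 10 as an alkene mixture. Catalytic DBU in toluene at 80 °C would then close 10 to pyrone 11 as in the second half of step 7.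

2. Step 8. Orientation control of the unsymmetrical aryne may be incomplete, giving some of the 5-methoxy regioisomer, or the aryne may be consumed before the hindered diene reacts. The fallback sets out from 11 and rejoins the route at 15. Commercial 2-(trimethylsilyl)-1,3-phenylene bis(trifluoromethanesulfonate) (C[Si](C)(C)c1c(OS(=O)(=O)C(F)(F)F)cccc1OS(=O)(=O)C(F)(F)F) with CsF in MeCN/PhMe would generate 3-(trifluoromethanesulfonyloxy)benzyne F2, which is more strongly polarised by the inductive triflyloxy group. Cycloaddition to 11 should give the triflyloxy bridged lactone F3, which loses CO2 to 8-(benzyloxy)-5,7-bis[1-(benzyloxy)-8-methoxynaphthalen-2-yl]naphthalen-1-yl trifluoromethanesulfonate F4. Cleavage of the S–O bond with Et4NOH in dioxane at rt would give 8-(benzyloxy)-5,7-bis[1-(benzyloxy)-8-methoxynaphthalen-2-yl]naphthalen-1-ol F5, and MeI with K2CO3 in DMF would methylate it to 15.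

3. Step 2. Formylation may stall because the peri methoxy group sequesters magnesium, or hydroxymethylation may occur at the para position C4 with diarylmethane formation. The fallback sets out from 2 and rejoins the route at 4. MOMCl and iPr2NEt in CH2Cl2 would give 1-methoxy-8-(methoxymethoxy)naphthalene F6. Directed ortho-metalation with nBuLi and TMEDA in THF at 0 °C, where the OMOM group is the stronger director and steers lithiation to C2, followed by a DMF quench, would give 8-methoxy-1-(methoxymethoxy)-2-naphthaldehyde F7. HCl in MeOH would then remove the acetal to give 4.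

**Further compounds**

F1 | step 7 | (Z)-{[2-(benzyloxy)-1-methoxyethenyl]oxy}trimethylsilane | CO/C(O[Si](C)(C)C)=C/OCc1ccccc1
F2 | step 8 | 3-(trifluoromethanesulfonyloxy)benzyne | O=S(=O)(OC1=CC=CC#C1)C(F)(F)F
F3 | step 8 | racemic bridged lactone as 14 but with OSO2CF3 in place of OMe at C8 | O=C1OC2(c3ccc4cccc(OC)c4c3OCc5ccccc5)C=C(c6ccc7cccc(OC)c7c6OCc8ccccc8)C1(OCc9ccccc9)c%10c(OS(=O)(=O)C(F)(F)F)cccc%102
F4 | step 8 | 8-(benzyloxy)-5,7-bis[1-(benzyloxy)-8-methoxynaphthalen-2-yl]naphthalen-1-yl trifluoromethanesulfonate | O=S(=O)(Oc1cccc2c(-c3ccc4cccc(OC)c4c3OCc5ccccc5)cc(-c6ccc7cccc(OC)c7c6OCc8ccccc8)c(OCc9ccccc9)c12)C(F)(F)F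
F5 | step 8 | 8-(benzyloxy)-5,7-bis[1-(benzyloxy)-8-methoxynaphthalen-2-yl]naphthalen-1-ol | Oc1cccc2c(-c3ccc4cccc(OC)c4c3OCc5ccccc5)cc(-c6ccc7cccc(OC)c7c6OCc8ccccc8)c(OCc9ccccc9)c12
F6 | step 2 | 1-methoxy-8-(methoxymethoxy)naphthalene | COCOc1cccc2cccc(OC)c12
F7 | step 2 | 8-methoxy-1-(methoxymethoxy)-2-naphthaldehyde | COCOc1c(C=O)ccc2cccc(OC)c12
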